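**Retrosynthetic overview**
1. The target is a tetramer, with units A, B, C, D from the top. The last step is one global hydrogenolysis (18 benzyl ethers, 2 aryl bromides).
2. Key disconnection: the pyran ring of unit B (bonds O1–C2 and C3–C4). It is made by an endo hetero-Diels–Alder reaction of an o-quinone methide with (Z)-4-benzyloxystyryl acetate, which sets C2, C3 and C4 all-cis in one step. It is the only ring built, and it is built last.
3. The o-quinone methide comes from the C8 Grignard reagent of the C–D dimer and an O-Boc salicylaldehyde. That aldehyde already carries unit A para to the Boc-bearing oxygen, which fixes A(4→6)B and B(4→8)C.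
4. C–D bond: SN1 coupling of an 8-iodo-4β-ol with 8-bromo-capped epicatechin, where only C6 is free and attack is from the β face.
5. A–aryl bond: aryllithium plus an epicatechin-derived 4-ketone, then ionic reduction with hydride from the β face, so the aryl group ends 4α. The pyran rings of A, C and D are bought in (−)-epicatechin.

Assumption: the SMILES is read literally, so units A and B are 2,3-cis-3,4-cis (4α) and unit C is 3,4-trans (4β); α is the face that carries the 2-aryl group.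

**Step 1**
Reactants: 1 (−)-epicatechin
Product: 3 3,5,7,3',4'-penta-O-benzyl-(−)-epicatechin, via tetrabenzyl ether 2 (not isolated)
Conditions: BnBr (4.4 equiv), K2CO3, DMF, 0 °C to rt; then NaH (1.5 equiv), BnBr (1.3 equiv), 0 °C to rt, same flask
Reagents that add atoms: benzyl bromide BrCc1ccccc1
Why: Williamson ether synthesis in which the mild base caps the four phenols first, so that no free phenol is left to open the pyran ring when NaH then benzylates the 3-OH, and C2 and C3 stay as bought.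

**Step 2**
Reactants: 3 penta-O-benzylepicatechin
Product: 4 8-bromo-penta-O-benzylepicatechin (unit D)
Conditions: NBS (1.0 equiv), CH2Cl2, −78 °C to rt
Reagents that add atoms: N-bromosuccinimide O=C1CCC(=O)N1Br
Why: Electrophilic aromatic bromination goes to C8, the most reactive position of the 5,7-dialkoxychroman ring, and caps it so that only C6 can later act as the nucleophile.

**Step 3**
Reactants: 3 penta-O-benzylepicatechin
Product: 5 4β-hydroxy-penta-O-benzylepicatechin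
Conditions: DDQ (1.5 equiv), CH2Cl2/H2O, rt
Reagents that add atoms: water O
Why: DDQ benzylic oxidation (hydride abstraction) gives the C4 cation stabilised by the dialkoxy ring, and water adds anti to the α-oriented 2-aryl and 3-OBn groups, so the carbinol is 4β.

**Step 4**
Reactants: 5 4β-hydroxy-penta-O-benzylepicatechin
Product: 6 8-iodo-4β-hydroxy-penta-O-benzylepicatechin (unit C)
Conditions: NIS (1.05 equiv), NaHCO3, CH2Cl2, 0 °C, dark
Reagents that add atoms: N-iodosuccinimide O=C1CCC(=O)N1I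
Why: Electrophilic aromatic iodination follows the same C8 preference as step 2 under buffered conditions that leave the 4-ol intact, and the iodine is both a cap against self-condensation and the later metalation handle.

**Step 5**
Reactants: 6 8-iodo-4β-ol (unit C); 4 8-bromide (unit D)
Product: 7 (8-iodo-penta-O-benzylepicatechin)-(4β→6)-(8-bromo-penta-O-benzylepicatechin)
Conditions: 4 (3 equiv, excess recovered), BF3·OEt2 (0.2 equiv), 4 Å MS, CH2Cl2, −78 to −30 °C
Reagents that add atoms: none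
Why: In this SN1 Friedel–Crafts alkylation the C4 cation of 6 is attacked by the only free ring-A position of 4 (C6) from the β face, anti to the 2-aryl and 3-OBn groups, which sets C4 of unit C as 4β (3,4-trans).

**Step 6**
Reactants: 5 4β-hydroxy-penta-O-benzylepicatechin
Product: 8 (2R,3S)-penta-O-benzyl-4-oxoepicatechin (2,3-cis flavanon-3-ol ether, unit A)
Conditions: (nPr4N)RuO4 (5 mol %), NMO (1.5 equiv), 4 Å MS, CH2Cl2, rt
Reagents that add atoms: none
Why: Ley–Griffith oxidation of the benzylic alcohol is neutral and fast, so the base-sensitive 2,3-cis arrangement next to the new ketone is kept.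

**Step 7**
Reactants: 9 3,5-bis(benzyloxy)phenol
Product: 11 3,5-bis(benzyloxy)-2,6-dibromo-4-iodophenol, via dibromophenol 10 (not isolated)
Conditions: NBS (2.0 equiv), iPr2NH (10 mol %), CH2Cl2, 0 °C; then NIS (1.1 equiv), TFA (0.3 equiv), MeCN, rt
Reagents that add atoms: N-bromosuccinimide O=C1CCC(=O)N1Br; N-iodosuccinimide O=C1CCC(=O)N1I
Why: Amine-mediated ortho-selective phenol bromination fills both positions next to the OH, so the following electrophilic iodination can only take the last C–H, para to the OH, which defines the later 4→6 connectivity.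

**Step 8**
Reactants: 11 dibromoiodophenol; 8 4-ketone
Product: 13 4β-[2,6-bis(benzyloxy)-3,5-dibromo-4-hydroxyphenyl]-4α-hydroxy-penta-O-benzylepicatechin, via dilithio species 12 (not isolated)
Conditions: 11 (1.3 equiv), nBuLi (2.6 equiv), THF, −78 °C; then 8, −78 to −40 °C; H2O
Reagents that add atoms: none
Why: After deprotonation of the phenol, iodine–lithium exchange is much faster than bromine–lithium exchange, and the aryllithium adds 1,2 to the ketone from the open β face, giving a C4 configuration that is erased in the next step.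

**Step 9**
Reactants: 13 tertiary alcohol
Product: 14 4α-[2,6-bis(benzyloxy)-3,5-dibromo-4-hydroxyphenyl]-penta-O-benzylepicatechin (2,3-cis-3,4-cis)
Conditions: Bu3SnH (2 equiv), TFA (10 equiv), CH2Cl2, 0 °C
Reagents that add atoms: none
Why: In this ionic hydrogenation TFA ionises the tertiary diaryl carbinol and the tin hydride delivers hydride to the β face, anti to the 2-aryl and 3-OBn groups, which pushes the aryl group to 4α and sets C4 of unit A under control of the bought C2 and C3.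

**Step 10**
Reactants: 14 dibromophenol carrying unit A
Product: 16 2,4-bis(benzyloxy)-5-bromo-6-hydroxy-3-(penta-O-benzylepicatechin-4α-yl)benzaldehyde, via aryllithium 15 (not isolated)
Conditions: nBuLi (2.1 equiv), THF, −78 °C; DMF (5 equiv), −78 °C to rt; aq. work-up
Reagents that add atoms: N,N-dimethylformamide CN(C)C=O
Why: In this bromine–lithium exchange and formylation the two bromines are interchanged by rotation about the aryl–C4 bond, so either gives the same ortho-lithiated phenolate, a second exchange on the dianion is disfavoured, and the remaining bromine simply caps the future C8 of unit B.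

**Step 11**
Reactants: 16 salicylaldehyde
Product: 17 2,4-bis(benzyloxy)-5-bromo-6-(tert-butoxycarbonyloxy)-3-(penta-O-benzylepicatechin-4α-yl)benzaldehyde
Conditions: Boc2O (1.3 equiv), DMAP (10 mol %), CH2Cl2, 0 °C to rt
Reagents that add atoms: di-tert-butyl dicarbonate CC(C)(C)OC(=O)OC(=O)OC(C)(C)C
Why: DMAP-catalysed O-acylation of the only free hydroxyl marks the oxygen para to unit A as the one that will become O1 of unit B.

**Step 12**
Reactants: 18 1-(benzyloxy)-4-ethynylbenzene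
Product: 19 (Z)-2-[4-(benzyloxy)phenyl]ethenyl acetate
Conditions: AcOH (1.2 equiv), Ru(2-methylallyl)2(dppb) (1 mol %), toluene, 50 °C
Reagents that add atoms: acetic acid CC(=O)O
Why: Ruthenium-vinylidene mediated anti-Markovnikov trans-addition of the acid to the terminal alkyne gives the (Z)-enol ester selectively, and this geometry later becomes the 2,3-cis relation of unit B.

**Step 13 (key step)**
Reactants: 7 C–D iodide; 17 O-Boc aldehyde; 19 (Z)-enol acetate
Product: 23 octadeca-O-benzyl-8(B),8(D)-dibromo tetramer with free 3-OH in unit B, via aryl Grignard 20 (not isolated), via o-quinone methide 21 (not isolated), via cycloadduct acetate 22 (not isolated)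
Conditions: 7, iPrMgCl·LiCl (1.05 equiv), THF, −30 °C; 17 (1.0 equiv), −78 °C; 19 (5 equiv), −78 °C to rt; then NaOMe, MeOH, 40 °C, same flask; chromatography
Reagents that add atoms: none
Why: In this Pettus-type anionic cascade the Grignard reagent adds to the aldehyde and an O-to-O Boc shift with loss of tert-butyl carbonate releases the (E)-o-quinone methide, whose methide carbon bonds to the acetoxy-bearing carbon of 19 because the 4-benzyloxyphenyl group is the stronger donor, and the suprafacial endo inverse-demand hetero-Diels–Alder reaction turns the Z alkene into 2,3-cis and the E/endo arrangement into 3,4-cis, while the face is chosen only by the enantiopure units A and C flanking the methide, so the wanted all-α isomer is separated from the all-β one after methanolysis of the acetate.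

**Step 14**
Reactants: 23 protected tetramer
Product: 24 target
Conditions: H2 (1 atm), Pd(OH)2/C, Et3N (2.5 equiv), THF/MeOH/H2O, rt; Sephadex LH-20, freeze-drying
Reagents that add atoms: none
Why: Catalytic hydrogenolysis removes all eighteen benzyl ethers and both aryl bromide caps in one operation under near-neutral conditions that touch neither the interflavan bonds nor any stereocenter.

**Compound list**
1 | (−)-epicatechin | Oc1cc(O)c2c(c1)O[C@H](c1ccc(O)c(O)c1)[C@H](O)C2 | starting material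
2 | 5,7,3',4'-tetra-O-benzyl-(−)-epicatechin | c1c(OCc9ccccc9)cc(OCc9ccccc9)c2c1O[C@H](c1ccc(OCc9ccccc9)c(OCc9ccccc9)c1)[C@H](O)C2 | intermediate
3 | 3,5,7,3',4'-penta-O-benzyl-(−)-epicatechin | c1c(OCc9ccccc9)cc(OCc9ccccc9)c2c1O[C@H](c1ccc(OCc9ccccc9)c(OCc9ccccc9)c1)[C@H](OCc9ccccc9)C2 | intermediate
4 | 8-bromo-penta-O-benzylepicatechin | Brc1c(OCc9ccccc9)cc(OCc9ccccc9)c2c1O[C@H](c1ccc(OCc9ccccc9)c(OCc9ccccc9)c1)[C@H](OCc9ccccc9)C2 | intermediate
5 | 4β-hydroxy-penta-O-benzylepicatechin | c1c(OCc9ccccc9)cc(OCc9ccccc9)c2c1O[C@H](c1ccc(OCc9ccccc9)c(OCc9ccccc9)c1)[C@H](OCc9ccccc9)[C@H]2O | intermediate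
6 | 8-iodo-4β-hydroxy-penta-O-benzylepicatechin | Ic1c(OCc9ccccc9)cc(OCc9ccccc9)c2c1O[C@H](c1ccc(OCc9ccccc9)c(OCc9ccccc9)c1)[C@H](OCc9ccccc9)[C@H]2O | intermediate
7 | (8-iodo-penta-O-benzylepicatechin)-(4β→6)-(8-bromo-penta-O-benzylepicatechin) | Ic3c(OCc9ccccc9)cc(OCc9ccccc9)c4c3O[C@H](c3ccc(OCc9ccccc9)c(OCc9ccccc9)c3)[C@H](OCc9ccccc9)[C@H]4c3c(OCc9ccccc9)c(Br)c4c(c3OCc9ccccc9)C[C@@H](OCc9ccccc9)[C@@H](c3ccc(OCc9ccccc9)c(OCc9ccccc9)c3)O4 | intermediate
8 | (2R,3S)-penta-O-benzyl-4-oxoepicatechin | c1c(OCc9ccccc9)cc(OCc9ccccc9)c2c1O[C@H](c1ccc(OCc9ccccc9)c(OCc9ccccc9)c1)[C@H](OCc9ccccc9)C2=O | intermediate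
9 | 3,5-bis(benzyloxy)phenol | Oc1cc(OCc2ccccc2)cc(OCc2ccccc2)c1 | starting material
10 | 3,5-bis(benzyloxy)-2,6-dibromophenol | Oc1c(Br)c(OCc2ccccc2)cc(OCc2ccccc2)c1Br | intermediate
11 | 3,5-bis(benzyloxy)-2,6-dibromo-4-iodophenol | Oc1c(Br)c(OCc2ccccc2)c(I)c(OCc2ccccc2)c1Br | intermediate
12 | lithium 3,5-bis(benzyloxy)-2,6-dibromo-4-lithiophenolate | [Li]Oc1c(Br)c(OCc2ccccc2)c([Li])c(OCc2ccccc2)c1Br | intermediate
13 | 4β-aryl-4α-hydroxy adduct of 8 | c1c(OCc9ccccc9)cc(OCc9ccccc9)c2c1O[C@H](c1ccc(OCc9ccccc9)c(OCc9ccccc9)c1)[C@H](OCc9ccccc9)[C@@]2(O)c1c(OCc9ccccc9)c(Br)c(O)c(Br)c1OCc9ccccc9 | intermediate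
14 | 4α-[2,6-bis(benzyloxy)-3,5-dibromo-4-hydroxyphenyl]-penta-O-benzylepicatechin | c1c(OCc9ccccc9)cc(OCc9ccccc9)c2c1O[C@H](c1ccc(OCc9ccccc9)c(OCc9ccccc9)c1)[C@H](OCc9ccccc9)[C@@H]2c1c(OCc9ccccc9)c(Br)c(O)c(Br)c1OCc9ccccc9 | intermediate
15 | ortho-lithiated lithium phenolate of 14 | c1c(OCc9ccccc9)cc(OCc9ccccc9)c2c1O[C@H](c1ccc(OCc9ccccc9)c(OCc9ccccc9)c1)[C@H](OCc9ccccc9)[C@@H]2c1c(OCc9ccccc9)c([Li])c(O[Li])c(Br)c1OCc9ccccc9 | intermediate
16 | 2,4-bis(benzyloxy)-5-bromo-6-hydroxy-3-(penta-O-benzylepicatechin-4α-yl)benzaldehyde | c1c(OCc9ccccc9)cc(OCc9ccccc9)c2c1O[C@H](c1ccc(OCc9ccccc9)c(OCc9ccccc9)c1)[C@H](OCc9ccccc9)[C@@H]2c1c(OCc9ccccc9)c(C=O)c(O)c(Br)c1OCc9ccccc9 | intermediate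
17 | O-Boc derivative of 16 | c1c(OCc9ccccc9)cc(OCc9ccccc9)c2c1O[C@H](c1ccc(OCc9ccccc9)c(OCc9ccccc9)c1)[C@H](OCc9ccccc9)[C@@H]2c1c(OCc9ccccc9)c(C=O)c(OC(=O)OC(C)(C)C)c(Br)c1OCc9ccccc9 | intermediate
18 | 1-(benzyloxy)-4-ethynylbenzene | C#Cc1ccc(OCc2ccccc2)cc1 | starting material
19 | (Z)-2-[4-(benzyloxy)phenyl]ethenyl acetate | CC(=O)O/C=C\c1ccc(OCc2ccccc2)cc1 | intermediate
20 | C8 arylmagnesium chloride of the C–D dimer | Cl[Mg]c3c(OCc9ccccc9)cc(OCc9ccccc9)c4c3O[C@H](c3ccc(OCc9ccccc9)c(OCc9ccccc9)c3)[C@H](OCc9ccccc9)[C@H]4c3c(OCc9ccccc9)c(Br)c4c(c3OCc9ccccc9)C[C@@H](OCc9ccccc9)[C@@H](c3ccc(OCc9ccccc9)c(OCc9ccccc9)c3)O4 | intermediate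
21 | (E)-o-quinone methide carrying unit A and the C–D dimer | O=C1C(Br)=C(OCc9ccccc9)C([C@@H]4c5c(OCc9ccccc9)cc(OCc9ccccc9)cc5O[C@H](c5ccc(OCc9ccccc9)c(OCc9ccccc9)c5)[C@@H]4OCc9ccccc9)=C(OCc9ccccc9)/C1=C\c3c(OCc9ccccc9)cc(OCc9ccccc9)c4c3O[C@H](c3ccc(OCc9ccccc9)c(OCc9ccccc9)c3)[C@H](OCc9ccccc9)[C@H]4c3c(OCc9ccccc9)c(Br)c4c(c3OCc9ccccc9)C[C@@H](OCc9ccccc9)[C@@H](c3ccc(OCc9ccccc9)c(OCc9ccccc9)c3)O4 | intermediate
22 | protected tetramer, unit B all-cis with 3-O-acetate | C(c9ccccc9)Oc1ccc([C@H]2Oc3c(Br)c(OCc9ccccc9)c([C@@H]4c5c(OCc9ccccc9)cc(OCc9ccccc9)cc5O[C@H](c5ccc(OCc9ccccc9)c(OCc9ccccc9)c5)[C@@H]4OCc9ccccc9)c(OCc9ccccc9)c3[C@@H](c3c(OCc9ccccc9)cc(OCc9ccccc9)c4c3O[C@H](c3ccc(OCc9ccccc9)c(OCc9ccccc9)c3)[C@H](OCc9ccccc9)[C@H]4c3c(OCc9ccccc9)c(Br)c4c(c3OCc9ccccc9)C[C@@H](OCc9ccccc9)[C@@H](c3ccc(OCc9ccccc9)c(OCc9ccccc9)c3)O4)[C@H]2OC(C)=O)cc1 | intermediate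
23 | protected tetramer, unit B with free 3-OH | C(c9ccccc9)Oc1ccc([C@H]2Oc3c(Br)c(OCc9ccccc9)c([C@@H]4c5c(OCc9ccccc9)cc(OCc9ccccc9)cc5O[C@H](c5ccc(OCc9ccccc9)c(OCc9ccccc9)c5)[C@@H]4OCc9ccccc9)c(OCc9ccccc9)c3[C@@H](c3c(OCc9ccccc9)cc(OCc9ccccc9)c4c3O[C@H](c3ccc(OCc9ccccc9)c(OCc9ccccc9)c3)[C@H](OCc9ccccc9)[C@H]4c3c(OCc9ccccc9)c(Br)c4c(c3OCc9ccccc9)C[C@@H](OCc9ccccc9)[C@@H](c3ccc(OCc9ccccc9)c(OCc9ccccc9)c3)O4)[C@H]2O)cc1 | intermediate
24 | target | Oc1ccc([C@H]2Oc3cc(O)c([C@@H]4c5c(O)cc(O)cc5O[C@H](c5ccc(O)c(O)c5)[C@@H]4O)c(O)c3[C@@H](c3c(O)cc(O)c4c3O[C@H](c3ccc(O)c(O)c3)[C@H](O)[C@H]4c3c(O)cc4c(c3O)C[C@@H](O)[C@@H](c3ccc(O)c(O)c3)O4)[C@H]2O)cc1 | target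

**Step count**
- Total step count: 14.
- Longest linear sequence: 9 (steps 1, 3, 6, 8, 9, 10, 11, 13, 14).

**Steps most likely to fail**

**Step 13.**
- The enol acetate is a weak dienophile. The stabilised, crowded o-quinone methide may react slowly or stepwise.
- The facial preference imposed by units A and C cannot be predicted with confidence. The product must be assigned by ROESY and CD.

The fallback sets out from 17 and from Grignard reagent 20 (made from 7) and comes back at 22. Commercial 2-bromo-1-[4-(benzyloxy)phenyl]ethanone and KOAc in DMF give 2-[4-(benzyloxy)phenyl]-2-oxoethyl acetate F1. TBSOTf and Et3N in CH2Cl2 at 0 °C turn it into (Z)-2-[4-(benzyloxy)phenyl]-2-[(tert-butyldimethylsilyl)oxy]ethenyl acetate F2. In F2 the silyloxy and aryl donors push in the same direction, so it is far more nucleophilic at the acetoxy-bearing carbon. Trapping 21 with it gives the 2α-silyloxy analogue of 22 F3. Here only C3 and C4 are set in the cycloaddition. Et3SiH with BF3·OEt2 in CH2Cl2 at −78 °C then ionises the C2 ketal and delivers hydride from the β face, anti to the 3-acetoxy and 4-aryl groups, to give 22.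

**Step 8.** A 2,6-dialkoxy aryllithium dianion must add to a hindered ketone. That ketone can enolise, epimerise at C3 or ring-open.

**Step 5.**
- The capped nucleophile is weak.
- The electron-rich aryl iodide can lose iodine under acid.

The fallback sets out from 6 (with 4) and comes back at 7. Compound 6 and 2-mercaptobenzothiazole with catalytic AcOH in CH2Cl2 give the 4β-(benzothiazol-2-ylthio) ether of 6 F4. AgBF4 then activates it thiophilically in the presence of 4 (3 equiv) in THF/CH2Cl2 at 0 °C under essentially acid-free conditions, giving 7.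

**Further compounds**
F1 | step 13 | 2-[4-(benzyloxy)phenyl]-2-oxoethyl acetate | CC(=O)OCC(=O)c1ccc(OCc2ccccc2)cc1
F2 | step 13 | (Z)-2-[4-(benzyloxy)phenyl]-2-[(tert-butyldimethylsilyl)oxy]ethenyl acetate | CC(=O)O/C=C(\O[Si](C)(C)C(C)(C)C)c1ccc(OCc2ccccc2)cc1
F3 | step 13 | 2α-silyloxy analogue of 22 | C(c9ccccc9)Oc1ccc([C@]2(O[Si](C)(C)C(C)(C)C)Oc3c(Br)c(OCc9ccccc9)c([C@@H]4c5c(OCc9ccccc9)cc(OCc9ccccc9)cc5O[C@H](c5ccc(OCc9ccccc9)c(OCc9ccccc9)c5)[C@@H]4OCc9ccccc9)c(OCc9ccccc9)c3[C@@H](c3c(OCc9ccccc9)cc(OCc9ccccc9)c4c3O[C@H](c3ccc(OCc9ccccc9)c(OCc9ccccc9)c3)[C@H](OCc9ccccc9)[C@H]4c3c(OCc9ccccc9)c(Br)c4c(c3OCc9ccccc9)C[C@@H](OCc9ccccc9)[C@@H](c3ccc(OCc9ccccc9)c(OCc9ccccc9)c3)O4)[C@H]2OC(C)=O)cc1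
F4 | step 5 | 4β-(benzothiazol-2-ylthio) ether of 6 | Ic1c(OCc9ccccc9)cc(OCc9ccccc9)c2c1O[C@H](c1ccc(OCc9ccccc9)c(OCc9ccccc9)c1)[C@H](OCc9ccccc9)[C@H]2Sc1nc3ccccc3s1
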